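## Analysis of the target

5-Hydroxyauranetin (12) is a flavone, a 2-aryl-4H-chromen-4-one. It consists of benzo ring A (C4a, C5–C8, C8a), pyranone ring C (O1, C2, C3, C4) and a 4-methoxyphenyl ring B on C2. It has no stereocentre, no stereogenic double bond and no hindered axis, so it is achiral and there are no stereochemical relationships to set. Ring A is fully substituted: C5 carries a free hydroxyl, C6, C7 and C8 carry methoxy groups, and C4a and C8a are the fusion atoms. Ring C adds a fifth ether at C3. Three features are sensitive:
- the C5 hydroxyl, which is hydrogen-bonded to the C4 carbonyl;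
- the para pair C5–OH/C8–OMe, which makes ring A a hydroquinone monoether that is easily oxidised to the 5,8-quinone;
- the pyranone, which strong nucleophiles open at C2.

The hard part is the hexasubstituted arene, because classical flavone syntheses need a penta-oxygenated benzene with one free position and must then single out one of several neighbouring oxygens. The strategy rests on the chain C5–C6–C7–C8, four adjacent oxygen-bearing carbons whose ends are para to each other and are bonded to C4a and C8a, the two carbons of a pyranone C=C bond. A squaric ester supplies four contiguous oxygenated carbons, and expanding a 4-alkoxycyclobutenone onto a neighbouring C=C–H unit gives exactly the free phenol para to an ether.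

## Retrosynthetic reasoning

**C5–C4a (12 ⇒ 9).** The last bond to be made is C5–C4a. Cutting it and returning the phenol proton to C4a gives dione 11. Retro-6π opening of 11 gives dienylketene 10, and joining C5 back to C8 gives cyclobutenone 9. This cut is preferred to any cut in ring C because it removes the hexasubstituted benzene from the problem: ring A is assembled with all its oxygens in place rather than functionalised. The forward reaction must open 9 with the pyranonyl group turned towards the ketene and then close onto the single pyranone C–H.

**C8–O–CH3 (9 ⇒ 8).** Removing the methyl group from the tertiary oxygen of 9 gives carbinol 8. This is where the C5 and C8 oxygens are told apart. The alkylated oxygen becomes the C8 ether and the ring carbonyl oxygen becomes the C5 phenol, so no late selective demethylation is needed. The methylation is a separate, silver-assisted step. A sulfonate-type methylating agent added to the crude alkoxide would also attack the nucleophilic pyranone carbonyl oxygen (pyrylium formation) and the hindered amine left from the metalation.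

**C8–C8a (8 ⇒ 5 + 6).** The bond between the carbinol carbon and the pyranone is cut to give dimethyl squarate 6 and the C6 carbanion 7 of arylpyranone 5. Carbonyl addition to 6 is the standard way to place a substituent at C4 of a cyclobutenone. It joins the two halves in one step, and all four ring A oxygens come from 6. The forward step needs deprotonation of 5 next to the ring oxygen by a hindered lithium amide, without attack on the electrophilic pyranone.

**C2–C1′ (5 ⇒ 3 + 4).** The aryl–pyranone bond is cut to bromopyranone 3 and boronic acid 4. C2–Br of 3 is a vinylogous acyl bromide and an excellent cross-coupling partner. An Achmatowicz ring expansion of an aryl furyl carbinol would also reach this ring, but its product lies two electrons below a 3-hydroxy-4-pyranone. Closing that gap needs acetal protection, enone epoxidation and acid rearrangement, or a second equivalent of halogen that the anisyl ring would not tolerate. That path costs three more steps than the coupling.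

**O–CH3 and C2–Br (3 ⇒ 2 ⇒ 1).** Removing the enol methyl ether and then the bromine leads to commercial 3-hydroxy-4H-pyran-4-one 1. Bromination comes first because the free enol directs the electrophile to C2. The ether is made next so that no acidic, metal-chelating hydroxyl enters the palladium and lithium steps.

## Alternatives that were turned down

**Alternative 1:** Ring C is opened at O1–C2 and the carbonyl carbon C4 is cut out on both sides (C4a–C4 and C4–C3). This leads to 2-methoxy-1-(4-methoxyphenyl)-3-[2,3,4,5-tetramethoxy-6-(methoxymethoxy)phenyl]propane-1,3-dione A1.
- *Forward key step:* 1-iodo-2,3,4,5-tetramethoxy-6-(methoxymethoxy)benzene A2, carbon monoxide A3 and the enolate of 2-methoxy-1-(4-methoxyphenyl)ethan-1-one A4 are joined on palladium by oxidative addition, insertion and enolate acylation. Acid then removes the acetal and closes the pyranone.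
- *For:* it is highly convergent, makes two C–C bonds in one operation, and the ring closure afterwards is trivial.
- *Against:* the C–I carbon of A2 is electron-rich and flanked by two alkoxy groups, so both oxidative addition and insertion are slowed. A hindered α-alkoxy enolate can instead be arylated directly or acylated on oxygen. A1 is more acidic than A4 and consumes enolate as it forms.
- *Against, on step economy:* A2 is itself the hexasubstituted, oxygen-differentiated benzene that makes the target hard, so the problem is moved rather than solved. C5 emerges as a methyl ether, so a chelation-controlled demethylation must follow.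
- *Comparison:* this route is stronger on convergence, and its final demethylation is dependable. The chosen route never has to prepare a fully substituted arene and delivers C5–OH free.

**Alternative 2:** Both bonds from ring A to ring C (O1–C8a and C4–C4a) are cut at once. This leads to (Z)-1-(2-hydroxy-3,4,5,6-tetramethoxyphenyl)-2-methoxy-3-(4-methoxyphenyl)prop-2-en-1-one A5.
- *Forward key step:* fluoride acts on 2,3,4,5-tetramethoxy-6-(trimethylsilyl)phenyl trifluoromethanesulfonate A6 to release 3,4,5,6-tetramethoxybenzyne A7. The carboxylate of (Z)-2-methoxy-3-(4-methoxyphenyl)prop-2-enoic acid A8 adds to it, and the aryl anion takes over the acyl group from oxygen.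
- *For:* A7 is symmetric, so there is no regiochemical question, and the step is metal-free and joins both ring A attachment points together.
- *Against:* the acyl shift must pass through a strained four-membered arrangement, and it competes with simple protonation of the aryl anion by the acid partner, which stops at the aryl ester. The enol-ether alkene of A8 is a further reaction site for an aryne. A6 is again a hexasubstituted benzene with a long preparation.
- *Against, on step economy:* A5 still needs ring closure, dehydrogenation to the flavone level and C5 demethylation.
- *Comparison:* it matches the chosen route in avoiding regiochemical issues at ring A. It loses on step economy both before and after the key step, whereas the chosen key step ends directly at 12.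

**Alternative 3:** Ring C is cut at C4–C4a and O1–C2, leading to 3,5,6,7,8,4′-hexamethoxyflavone A9.
- *Forward key step:* 2,3,4,5-tetramethoxyphenol A10 and ethyl 2-methoxy-3-(4-methoxyphenyl)-3-oxopropanoate A11 are heated together. C-acylation and cyclodehydration take place in one flask (Mentzer-type pyrone synthesis).
- *For:* it is the shortest plan on paper, one step to the full skeleton plus one well-behaved chelation-controlled demethylation at C5.
- *Against:* this thermal condensation relies on very nucleophilic polyhydroxybenzenes. A10 is a monophenol whose only free carbon is crowded. The Pechmann manifold, with the arene attacking the ketone and the phenol attacking the ester, leads to the isomeric coumarin skeleton. The α-methoxy group lowers the enol content and adds bulk, and the temperatures required invite retro-Claisen cleavage of A11. A10 must also be made in several steps.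
- *Comparison:* with A10 in hand this route is as short as the chosen one or shorter, and its last step is more certain than a new pericyclic substrate. The chosen route offers a constitution fixed by the bonds already present in 9, with no chromone/coumarin ambiguity and three purchasable building blocks.

Key step: step 6

Remark on stereochemistry: 12 is achiral, so the structure drawn is the only species that exists. Compounds 8, 9 and 11 are racemic, and their single stereocentre is erased on the way to 12.

## Route

Step 1
Reactants: 1 3-hydroxy-4H-pyran-4-one (pyromeconic acid)
Product: 2 2-bromo-3-hydroxy-4H-pyran-4-one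
Conditions: NBS (1.0 equiv), MeCN, 0 °C → rt, dark
Reagents that add atoms: N-bromosuccinimide, O=C1CCC(=O)N1Br
Why: Electrophilic bromination of an enol; the C3 hydroxyl makes C2 the enol β-carbon, the site at which 3-hydroxy-4-pyranones also take Mannich and hydroxymethylation electrophiles. One equivalent of NBS at low temperature should therefore brominate C2 and leave C5 and C6 untouched.

Step 2
Reactants: 2 2-bromo-3-hydroxy-4H-pyran-4-one
Product: 3 2-bromo-3-methoxy-4H-pyran-4-one
Conditions: MeI (5 equiv), K2CO3, acetone, rt
Reagents that add atoms: iodomethane, CI
Why: Williamson O-methylation of an acidic enol, as is routine for maltol- and kojic-acid-type hydroxypyranones. The large excess of MeI at room temperature makes methylation faster than displacement of the vinylogous acyl bromide of 3 by remaining enolate.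

Step 3
Reactants: 3 2-bromo-3-methoxy-4H-pyran-4-one; 4 4-methoxyphenylboronic acid
Product: 5 3-methoxy-2-(4-methoxyphenyl)-4H-pyran-4-one
Conditions: Pd(dppf)Cl2 (3 mol %), K2CO3, 1,4-dioxane/H2O, 80 °C
Reagents that add atoms: none
Why: Suzuki–Miyaura coupling; C2–Br is a β-bromo enone bond that adds readily to Pd(0). A carbonate base at moderate temperature spares the base-sensitive pyranone.

Step 4
Reactants: 5 3-methoxy-2-(4-methoxyphenyl)-4H-pyran-4-one; 6 dimethyl squarate (3,4-dimethoxycyclobut-3-ene-1,2-dione)
Product: 8 4-hydroxy-2,3-dimethoxy-4-[5-methoxy-6-(4-methoxyphenyl)-4-oxo-4H-pyran-2-yl]cyclobut-2-en-1-one (racemic), via 6-lithiopyranone 7 (not isolated)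
Conditions: TMPH, n-BuLi, THF, 0 °C (LiTMP, 1.05 equiv); 5 added at −78 °C, 15 min; cannulated into 6 (1.3 equiv), THF, −78 °C; aq NH4Cl, −78 °C
Reagents that add atoms: none
Why: Deprotonative lithiation next to the ring oxygen, then 1,2-addition of the organolithium to a squarate carbonyl, the standard entry to 4-substituted 4-hydroxycyclobutenones. C6–H is the most acidic C–H of 5 (sp2, α to O1, the position at which chromones are lithiated by hindered amides at −78 °C); LiTMP is too bulky to add to the ring, and adding 5 to the base keeps 7 away from unmetalated 5. The new stereocentre forms racemic and is destroyed in step 6.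

Step 5
Reactants: 8 4-hydroxy-2,3-dimethoxy-4-[5-methoxy-6-(4-methoxyphenyl)-4-oxo-4H-pyran-2-yl]cyclobut-2-en-1-one
Product: 9 2,3,4-trimethoxy-4-[5-methoxy-6-(4-methoxyphenyl)-4-oxo-4H-pyran-2-yl]cyclobut-2-en-1-one (racemic)
Conditions: MeI (excess), Ag2O, 4 Å MS, MeCN, rt, dark
Reagents that add atoms: iodomethane, CI
Why: Purdie methylation, the mild method commonly used for tertiary 4-hydroxycyclobutenones; it avoids strong base and leaves the weakly nucleophilic pyranone carbonyl alone. It replaces a one-flask methyl triflate quench, which would also methylate that carbonyl oxygen (4-methoxypyrylium salt) and the tetramethylpiperidine carried over from step 4.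

Step 6
Reactants: 9 2,3,4-trimethoxy-4-[5-methoxy-6-(4-methoxyphenyl)-4-oxo-4H-pyran-2-yl]cyclobut-2-en-1-one
Product: 12 5-hydroxyauranetin [5-hydroxy-3,6,7,8-tetramethoxy-2-(4-methoxyphenyl)-4H-chromen-4-one], via dienylketene 10 (not isolated), via cyclohexadienone 11 (not isolated)
Conditions: p-xylene (0.02 M, degassed), 138 °C, Ar
Reagents that add atoms: none
Why: Moore-type thermal ring expansion of a 4-alkenyl/heteroaryl-4-alkoxycyclobutenone to a hydroquinone monoether, here with a pyranon-2-yl arm that is a new member of a well-studied class. Heating breaks the C1–C4 bond of 9 in a conrotatory 4π opening, and because the C4 methoxy donor prefers to rotate outward, the pyranonyl group rotates inward and the Z-dienylketene 10 has the pyranone C–H next to the ketene. Ring A then closes by a disrotatory 6π electrocyclisation over the ketene C=C, the central C=C and the pyranone C=C bond, which forms the one new skeletal bond, C5–C4a in flavone numbering. The polarity is matched, since the ketene carbon is the electrophile and the pyranone carbon is α to the carbonyl and β to the ring oxygen, the nucleophilic end of a vinylogous ester; little aromatic stabilisation is lost, so the arm should behave like an alkenyl rather than an aryl group. Dione 11 holds its C4a proton between two carbonyl groups, so enolisation to the chelated C5 phenol is fast and irreversible and pulls the reversible opening forward. Site selectivity needs no control, because the atom on the other side of the attachment point is the ring oxygen and closure there gives no stable product. No stereocentre is created in 12: C4 of 9 is destroyed in the opening and C4a of 11 in the proton shift. High dilution and exclusion of air and moisture guard the ketene against dimerisation and hydration and the product against oxidation to the quinone.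

## Compound list

1 | 3-hydroxy-4H-pyran-4-one (pyromeconic acid) | O=c1ccocc1O | starting material
2 | 2-bromo-3-hydroxy-4H-pyran-4-one | O=c1ccoc(Br)c1O | intermediate
3 | 2-bromo-3-methoxy-4H-pyran-4-one | COc1c(Br)occc1=O | intermediate
4 | 4-methoxyphenylboronic acid | COc1ccc(B(O)O)cc1 | starting material
5 | 3-methoxy-2-(4-methoxyphenyl)-4H-pyran-4-one | COc1ccc(-c2occc(=O)c2OC)cc1 | intermediate
6 | dimethyl squarate | COC1=C(OC)C(=O)C1=O | starting material
7 | [5-methoxy-6-(4-methoxyphenyl)-4-oxo-4H-pyran-2-yl]lithium (not isolated) | [Li]c1cc(=O)c(OC)c(-c2ccc(OC)cc2)o1 | intermediate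
8 | 4-hydroxy-2,3-dimethoxy-4-[5-methoxy-6-(4-methoxyphenyl)-4-oxo-4H-pyran-2-yl]cyclobut-2-en-1-one (racemic) | COC1=C(OC)C(O)(c2cc(=O)c(OC)c(-c3ccc(OC)cc3)o2)C1=O | intermediate
9 | 2,3,4-trimethoxy-4-[5-methoxy-6-(4-methoxyphenyl)-4-oxo-4H-pyran-2-yl]cyclobut-2-en-1-one (racemic) | COC1=C(OC)C(OC)(c2cc(=O)c(OC)c(-c3ccc(OC)cc3)o2)C1=O | intermediate
10 | (3Z)-2,3,4-trimethoxy-4-[5-methoxy-6-(4-methoxyphenyl)-4-oxo-4H-pyran-2-yl]buta-1,3-dien-1-one (not isolated) | O=C=C(OC)/C(OC)=C(/OC)c1cc(=O)c(OC)c(-c2ccc(OC)cc2)o1 | intermediate
11 | 3,6,7,8-tetramethoxy-2-(4-methoxyphenyl)-4aH-chromene-4,5-dione (racemic at C4a, not isolated) | COC1=C(OC)C(=O)C2C(=O)C(OC)=C(c3ccc(OC)cc3)OC2=C1OC | intermediate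
12 | 5-hydroxyauranetin, 5-hydroxy-3,6,7,8-tetramethoxy-2-(4-methoxyphenyl)-4H-chromen-4-one (achiral) | COc1ccc(-c2oc3c(OC)c(OC)c(OC)c(O)c3c(=O)c2OC)cc1 | target

## Step count and least certain steps

Total step count: 6. Longest linear sequence: 6 steps (1 → 2 → 3 → 5 → 8 → 9 → 12). Compounds 4 and 6 are bought.

**Step 6 (key step).**
- *What may go wrong:* the 6π closure may be too slow. The pyranone alkene belongs to a cross-conjugated vinylogous ester and is less nucleophilic than the donor-substituted arenes and furans usually employed. The ketene would then mostly re-close, and over long heating it would be lost by dimerisation, hydration or unspecific decomposition.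
- *Fallback (from 6, back at 12):* ring A is still drawn from the squarate, but on the best-documented kind of arm, a simple alkenyl group, and ring C is built afterwards by classical flavonol chemistry.
  - 1-Ethoxyvinyllithium (ethyl vinyl ether, t-BuLi) is added to 6 at −78 °C. The alkoxide, here free of amine and pyranone, is trapped with MeOTf to give 4-(1-ethoxyethenyl)-2,3,4-trimethoxycyclobut-2-en-1-one F1.
  - Heating in toluene gives 5-ethoxy-2,3,4-trimethoxyphenol F2 by the same 4π/6π sequence.
  - A Hoesch reaction with methoxyacetonitrile (ZnCl2, HCl, then water) acylates the only free ring position, ortho to the hydroxyl. It gives 1-(2-ethoxy-6-hydroxy-3,4,5-trimethoxyphenyl)-2-methoxyethan-1-one F3.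
  - Allan–Robinson condensation with 4-methoxybenzoic anhydride and its sodium salt closes ring C to 5-ethoxy-3,6,7,8-tetramethoxy-2-(4-methoxyphenyl)-4H-chromen-4-one F4.
  - BCl3 in CH2Cl2 removes only the ether peri to the carbonyl, by chelation, and gives 12.
  - The price is five operations and a late dealkylation.

**Step 4.**
- *What may go wrong:* the lithiated pyranone may add to unmetalated 5. Deprotonation may compete at C5 and be followed by ring opening through β-elimination of the ring oxygen. Residual amide may attack 6.
- *Fallback (from 5, back at 8):* the carbanion is generated by halogen–metal exchange instead of by a strong base.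
  - Mild zincation of 5 with TMPZnCl·LiCl in THF gives chloro[5-methoxy-6-(4-methoxyphenyl)-4-oxo-4H-pyran-2-yl]zinc F5.
  - Iodolysis converts F5 into 6-iodo-3-methoxy-2-(4-methoxyphenyl)-4H-pyran-4-one F6, an isolable compound in which the site of metalation can be verified.
  - Iodine–magnesium exchange with iPrMgCl·LiCl at −78 °C, with neither amine nor C6–H pyranone present, gives chloro[5-methoxy-6-(4-methoxyphenyl)-4-oxo-4H-pyran-2-yl]magnesium F7.
  - F7 is added to 6 at once and quenched with NH4Cl to give 8.

**Step 5.**
- *What may go wrong:* alkylation of a hindered, electron-poor tertiary alcohol may be sluggish. Prolonged contact with the basic silver oxide surface may then cause ring opening or rearrangement of the hydroxycyclobutenone.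
- *Fallback (from 8, back at 12):* the methylation is moved behind the ring expansion.
  - Carbinol 8 is heated as in step 6, where the hydroxyl group also rotates outward. This gives 5,8-dihydroxy-3,6,7-trimethoxy-2-(4-methoxyphenyl)-4H-chromen-4-one F8, which is handled under argon.
  - One equivalent of dimethyl sulfate with K2CO3 in acetone methylates the free C8 hydroxyl in preference to the C5 hydroxyl, which is deactivated by chelation to C4=O. This is the usual reactivity order in flavones, and it gives 12.

**Step 1 (together with steps 2 and 3).**
- *What may go wrong:* a second bromination or attack at C5 may occur in step 1. In step 2 the activated C2 bromide may be lost by nucleophilic displacement.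
- *Fallback (from 1, back at 5):* halogen is avoided altogether.
  - Compound 1 is O-methylated (MeI, K2CO3) to 3-methoxy-4H-pyran-4-one F9.
  - TMPZnCl·LiCl metalates C2, the C–H flanked by the ring oxygen and the methoxy group, to give chloro(3-methoxy-4-oxo-4H-pyran-2-yl)zinc F10.
  - Negishi coupling with 4-iodoanisole in the same flask (Pd catalyst) gives 5.

## Further compounds

F1 | step 6 | 4-(1-ethoxyethenyl)-2,3,4-trimethoxycyclobut-2-en-1-one (racemic) | C=C(OCC)C1(OC)C(OC)=C(OC)C1=O
F2 | step 6 | 5-ethoxy-2,3,4-trimethoxyphenol | CCOc1cc(O)c(OC)c(OC)c1OC
F3 | step 6 | 1-(2-ethoxy-6-hydroxy-3,4,5-trimethoxyphenyl)-2-methoxyethan-1-one | CCOc1c(OC)c(OC)c(OC)c(O)c1C(=O)COC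
F4 | step 6 | 5-ethoxy-3,6,7,8-tetramethoxy-2-(4-methoxyphenyl)-4H-chromen-4-one | CCOc1c(OC)c(OC)c(OC)c2oc(-c3ccc(OC)cc3)c(OC)c(=O)c12
F5 | step 4 | chloro[5-methoxy-6-(4-methoxyphenyl)-4-oxo-4H-pyran-2-yl]zinc | Cl[Zn]c1cc(=O)c(OC)c(-c2ccc(OC)cc2)o1
F6 | step 4 | 6-iodo-3-methoxy-2-(4-methoxyphenyl)-4H-pyran-4-one | COc1ccc(-c2oc(I)cc(=O)c2OC)cc1
F7 | step 4 | chloro[5-methoxy-6-(4-methoxyphenyl)-4-oxo-4H-pyran-2-yl]magnesium | Cl[Mg]c1cc(=O)c(OC)c(-c2ccc(OC)cc2)o1
F8 | step 5 | 5,8-dihydroxy-3,6,7-trimethoxy-2-(4-methoxyphenyl)-4H-chromen-4-one | COc1ccc(-c2oc3c(O)c(OC)c(OC)c(O)c3c(=O)c2OC)cc1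
F9 | step 1 | 3-methoxy-4H-pyran-4-one | COc1coccc1=O
F10 | step 1 | chloro(3-methoxy-4-oxo-4H-pyran-2-yl)zinc | Cl[Zn]c1occc(=O)c1OC
A1 | alternative 1 | 2-methoxy-1-(4-methoxyphenyl)-3-[2,3,4,5-tetramethoxy-6-(methoxymethoxy)phenyl]propane-1,3-dione (C2 configurationally labile) | COCOc1c(OC)c(OC)c(OC)c(OC)c1C(=O)C(OC)C(=O)c1ccc(OC)cc1
A2 | alternative 1 | 1-iodo-2,3,4,5-tetramethoxy-6-(methoxymethoxy)benzene | COCOc1c(I)c(OC)c(OC)c(OC)c1OC
A3 | alternative 1 | carbon monoxide | [C-]#[O+]
A4 | alternative 1 | 2-methoxy-1-(4-methoxyphenyl)ethan-1-one | COCC(=O)c1ccc(OC)cc1
A5 | alternative 2 | (Z)-1-(2-hydroxy-3,4,5,6-tetramethoxyphenyl)-2-methoxy-3-(4-methoxyphenyl)prop-2-en-1-one | COc1ccc(/C=C(\OC)C(=O)c2c(O)c(OC)c(OC)c(OC)c2OC)cc1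
A6 | alternative 2 | 2,3,4,5-tetramethoxy-6-(trimethylsilyl)phenyl trifluoromethanesulfonate | COc1c(OC)c(OC)c([Si](C)(C)C)c(OS(=O)(=O)C(F)(F)F)c1OC
A7 | alternative 2 | 3,4,5,6-tetramethoxybenzyne | COC1=C(OC)C(OC)=C(OC)C#C1
A8 | alternative 2 | (Z)-2-methoxy-3-(4-methoxyphenyl)prop-2-enoic acid | COc1ccc(/C=C(\OC)C(=O)O)cc1
A9 | alternative 3 | 3,5,6,7,8,4′-hexamethoxyflavone | COc1ccc(-c2oc3c(OC)c(OC)c(OC)c(OC)c3c(=O)c2OC)cc1
A10 | alternative 3 | 2,3,4,5-tetramethoxyphenol | COc1cc(O)c(OC)c(OC)c1OC
A11 | alternative 3 | ethyl 2-methoxy-3-(4-methoxyphenyl)-3-oxopropanoate (racemic, enolisable) | CCOC(=O)C(OC)C(=O)c1ccc(OC)cc1
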